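A direct plan would fold the acyclic 4-oxofarnesoate A1, an allylic acetate that also carries an allylsilane, into the ten-membered germacrenone A2 by a C6–C7 closure, close C5–C10 across the ring with acid to the eudesmane ketone A3, then adjust C8 and oxidise C3–H and C5–H last. Its weakest steps would be the ten-membered ring closure of A1, which would lack close precedent and would compete with oligomerisation; the transannular cation–olefin closure of A2, in which the acid could also shift the 4(15) or 11(13) alkene or epimerise C7; and the late hydroxylation of the tertiary C5–H, which would compete with over-oxidation of three alkenes.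

The target's cis pair of C7 acrylate and C8 oxygen on ring B is the retron of an allylmetal–aldehyde addition, so ring B is closed last, at C7–C8, by an intramolecular Barbier allylation: a (2Z)-2-(bromomethyl)enoate arm on C5 adds through C7 to a lactol-masked aldehyde arm on C10, which forms the ring, both stereocentres and the acrylate in one operation. Ring A is (R)-carvone: its isopropenyl-bearing carbon directs C5, a Ueno–Stork cyclisation relays C5 to C10, and the isopropenyl group is then excised to the C3 carbonyl. The C3 and C5 oxygens and the 4(15)-methylene are thus built in; no medium ring, cationic closure or late C–H oxidation is needed.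

Key step: step 9

Remark: atom numbers C1–C15 are the eudesmane numbers of the target. The acetal carbon, the carbinol carbon of 11, the sulfoxide sulfur and C3 of 14 would form as epimer mixtures that are removed later, so the SMILES leave them undefined. Partial exchange of the ethyl acetal for a methyl acetal in step 8 would be without consequence.

Step 1
Reactants: 1 (R)-(−)-carvone
Product: 3 (5R,6S)-2-methyl-6-[(phenylsulfanyl)methyl]-5-(prop-1-en-2-yl)cyclohex-2-en-1-one, via silyl dienol ether 2 (not isolated)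
Conditions: LiN(iPr)2, THF, −78 °C; Me3SiCl; then PhSCH2Cl, ZnBr2 (5 mol%), CH2Cl2, 0 °C to rt
Reagents that add atoms: chloromethyl phenyl sulfide, ClCSc1ccccc1
Why: Kinetic deprotonation at the α'-carbon (C4 of the target) gives the cross-conjugated silyl dienol ether, which the thionium ion from the α-chloro sulfide alkylates at that carbon (Lewis-acid α-(phenylthio)methylation of a silyl enol ether) anti to the isopropenyl group; the new centre only holds the masked C15 methylene and its configuration has no consequence.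

Step 2
Reactants: 3 (5R,6S)-2-methyl-6-[(phenylsulfanyl)methyl]-5-(prop-1-en-2-yl)cyclohex-2-en-1-one; 4 methyl acetate
Product: 5 methyl 2-[(1R,5R,6S)-1-hydroxy-2-methyl-6-[(phenylsulfanyl)methyl]-5-(prop-1-en-2-yl)cyclohex-2-en-1-yl]acetate
Conditions: LiN(iPr)2, 4, THF, −78 °C; then 3, −78 °C, 30 min; AcOH quench at −78 °C
Reagents that add atoms: none
Why: Aldol 1,2-addition of the lithium ester enolate, which should be faster than enolisation at −78 °C: as in hydride and organometallic additions to carvone, the nucleophile enters axially, anti to the equatorial isopropenyl group, so the hydroxyl ends up cis to the isopropenyl group, which sets C5.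

Step 3
Reactants: 5 methyl 2-[(1R,5R,6S)-1-hydroxy-2-methyl-6-[(phenylsulfanyl)methyl]-5-(prop-1-en-2-yl)cyclohex-2-en-1-yl]acetate
Product: 6 methyl 2-[(1R,5R,6S)-1-(2-bromo-1-ethoxyethoxy)-2-methyl-6-[(phenylsulfanyl)methyl]-5-(prop-1-en-2-yl)cyclohex-2-en-1-yl]acetate
Conditions: Br2, ethyl vinyl ether, CH2Cl2, −78 °C; then 5, PhNMe2, −78 °C to rt
Reagents that add atoms: ethyl vinyl ether, C=COCC; bromine, BrBr
Why: Mixed bromoacetal formation: the tertiary allylic alcohol captures the α-bromo oxocarbenium ion from preformed 1,2-dibromo-1-ethoxyethane under amine buffering, so that neither free bromine nor acid meets the sulfide or the alcohol; the acetal carbon forms as both epimers and later becomes the C8 aldehyde.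

Step 4
Reactants: 6 methyl 2-[(1R,5R,6S)-1-(2-bromo-1-ethoxyethoxy)-2-methyl-6-[(phenylsulfanyl)methyl]-5-(prop-1-en-2-yl)cyclohex-2-en-1-yl]acetate
Product: 7 methyl 2-[(3aR,6R,7S,7aR)-2-ethoxy-3a-methyl-7-[(phenylsulfanyl)methyl]-6-(prop-1-en-2-yl)octahydro-1-benzofuran-7a-yl]acetate
Conditions: Bu3SnH (1.3 equiv, syringe pump), AIBN (0.1 equiv), PhH, 80 °C, 0.02 M
Reagents that add atoms: none
Why: Ueno–Stork radical cyclisation, well precedented for bromoacetals of tertiary carvone-derived allylic alcohols: the primary radical adds 5-exo-trig to the methyl-bearing alkene carbon, the only mode that gives a cis-fused five-membered ring, so C9 is delivered to the face of the C5 oxygen and the quaternary C10 is set with its methyl trans to that oxygen, while the sulfide, the ester and the isopropenyl group are inert to the tin radical.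

Step 5
Reactants: 7 methyl 2-[(3aR,6R,7S,7aR)-2-ethoxy-3a-methyl-7-[(phenylsulfanyl)methyl]-6-(prop-1-en-2-yl)octahydro-1-benzofuran-7a-yl]acetate
Product: 8 2-[(3aR,6R,7S,7aR)-2-ethoxy-3a-methyl-7-[(phenylsulfanyl)methyl]-6-(prop-1-en-2-yl)octahydro-1-benzofuran-7a-yl]acetaldehyde
Conditions: iBu2AlH (1.1 equiv), CH2Cl2, −78 °C; aqueous potassium sodium tartrate
Reagents that add atoms: none
Why: Partial reduction of the methyl ester through the aluminium hemiacetal that is stable at −78 °C, with no other reducible group in the molecule and no new stereocentre.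

Step 6
Reactants: 8 2-[(3aR,6R,7S,7aR)-2-ethoxy-3a-methyl-7-[(phenylsulfanyl)methyl]-6-(prop-1-en-2-yl)octahydro-1-benzofuran-7a-yl]acetaldehyde; 9 methyl propiolate
Product: 11 methyl 4-[(3aR,6R,7S,7aR)-2-ethoxy-3a-methyl-7-[(phenylsulfanyl)methyl]-6-(prop-1-en-2-yl)octahydro-1-benzofuran-7a-yl]-3-hydroxy-2-methylidenebutanoate, via vinylalane 10 (not isolated)
Conditions: iBu2AlH, HMPA, THF, 0 °C; 9, 0 °C, 1 h; then 8, 0 °C to rt
Reagents that add atoms: none
Why: Vinylalumination: hydroalumination of the propiolate places aluminium on the α-carbon and the vinylalane adds to the aldehyde to give the Morita–Baylis–Hillman-type adduct without an amine catalyst, so the β-alkoxy aldehyde is not exposed to base; the two carbinol epimers converge in the next step.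

Step 7
Reactants: 11 methyl 4-[(3aR,6R,7S,7aR)-2-ethoxy-3a-methyl-7-[(phenylsulfanyl)methyl]-6-(prop-1-en-2-yl)octahydro-1-benzofuran-7a-yl]-3-hydroxy-2-methylidenebutanoate
Product: 12 methyl (2Z)-2-(bromomethyl)-4-[(3aR,6R,7S,7aR)-2-ethoxy-3a-methyl-7-[(phenylsulfanyl)methyl]-6-(prop-1-en-2-yl)octahydro-1-benzofuran-7a-yl]but-2-enoate
Conditions: NBS, Me2S, CH2Cl2, −20 °C (reagent preformed); then 11, 0 °C to rt
Reagents that add atoms: N-bromosuccinimide, O=C1CCC(=O)N1Br
Why: Corey–Kim-type bromination with allylic transposition: bromide attacks the activated alcohol at the methylene terminus (SN2′) and gives the thermodynamically preferred (2Z)-2-(bromomethyl)enoate with C6 cis to CH2Br, the geometry that the ring closure needs, while the preformed sulfonium reagent spares the acetal and the aryl sulfide.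

Step 8
Reactants: 12 methyl (2Z)-2-(bromomethyl)-4-[(3aR,6R,7S,7aR)-2-ethoxy-3a-methyl-7-[(phenylsulfanyl)methyl]-6-(prop-1-en-2-yl)octahydro-1-benzofuran-7a-yl]but-2-enoate
Product: 16 methyl (2Z)-2-(bromomethyl)-4-[(3aR,7aS)-2-ethoxy-3a-methyl-7-methylidene-6-oxooctahydro-1-benzofuran-7a-yl]but-2-enoate, via methoxy hydroperoxide 13 (not isolated), via TEMPO ether 14 (not isolated), via keto sulfoxide 15 (not isolated)
Conditions: O3, CH2Cl2/MeOH, −78 °C (Sudan red end point); FeSO4·7H2O (1.2 equiv), TEMPO (1.5 equiv), −78 to 0 °C; mCPBA (1.2 equiv), 0 °C; then 40 °C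
Reagents that add atoms: TEMPO, CC1(C)CCCC(C)(C)N1[O]
Why: Oxodealkenylation of a terpene isopropenyl group: ozone cleaves only the electron-rich 1,1-disubstituted alkene (and oxidises the sulfide to the sulfoxide) to an α-methoxy hydroperoxide, divalent iron reduces the O–O bond, the alkoxyl radical loses methyl acetate by β-scission, TEMPO traps the C3 radical and the peracid turns the alkoxyamine into the ketone, after which the β-sulfinyl ketone loses benzenesulfenic acid by thermal syn-elimination to the exocyclic enone; the C3 stereocentre that controlled C5 is removed and no new one is formed.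

Step 9
Reactants: 16 methyl (2Z)-2-(bromomethyl)-4-[(3aR,7aS)-2-ethoxy-3a-methyl-7-methylidene-6-oxooctahydro-1-benzofuran-7a-yl]but-2-enoate
Product: 19 methyl (5S,7R,8R,10R)-5α,8β-dihydroxy-3-oxoeudesma-4(15),11(13)-dien-12-oate, via lactol 17 (not isolated), via allylindium reagent 18 (not isolated)
Conditions: 1 M aq HCl, THF, rt; then In powder (2 equiv), THF/H2O, rt, 0.01 M; work-up at pH 7
Reagents that add atoms: water, O
Why: Aqueous acid hydrolyses the mixed acetal to lactol 17, which is in equilibrium with the 5-hydroxy aldehyde, and zerovalent indium inserts into the allylic C–Br bond to give the 2-(methoxycarbonyl)allyl indium reagent 18, which adds through its γ-carbon C7 to the aldehyde carbon C8 in a closed chair-like Zimmerman–Traxler transition state (an intramolecular Barbier allylation; the closest known reaction type is the zinc-, chromium- or indium-mediated cyclisation of ω-formyl 2-(bromomethyl)alk-2-enoates to carbocycles that carry a cis α-methylene-γ-hydroxy ester unit). Ring B closes 6-exo-trig with respect to the aldehyde, and attack through C13 instead would need an eight-membered ring. The cis relation of C7 and C8 follows from the (Z)-allyl unit, which must hold C6 axial and C9 equatorial on the metallacyclic chair if a six-membered carbocycle is to form. The facial sense follows from ring A, whose chair holds the two arms trans-diequatorial with 10β-CH3 and 5α-OH axial: of the two cis-fused transition states, the one with the bulky C11 unit equatorial (7β) and only the small carbonyl oxygen axial (8β, syn to the methyl) should be preferred over the one that puts C11 axial and 1,3-diaxial to the 5α-oxygen, so C7 and C8 both become R. The step needs chemoselectivity for the aldehyde over the C3 enone and the ester, which the water-tolerant indium reagent, the low electrophilicity of the hindered conjugated ketone and the bridged bicyclo[3.2.1] geometry that attack on C3 would require should secure, and the near-neutral aqueous medium should leave the 8β-hydroxy ester unlactonised.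

Step 10
Reactants: 19 methyl (5S,7R,8R,10R)-5α,8β-dihydroxy-3-oxoeudesma-4(15),11(13)-dien-12-oate
Product: 20 methyl (5S,7R,8R,10R)-8β-acetoxy-5α-hydroxy-3-oxoeudesma-4(15),11(13)-dien-12-oate
Conditions: Ac2O, DMAP, pyridine, CH2Cl2, 0 °C to rt
Reagents that add atoms: acetic anhydride, CC(=O)OC(C)=O
Why: DMAP-catalysed acetylation of the only secondary hydroxyl, carried out at once so that the cis 8-hydroxy ester cannot lactonise; the tertiary 5-hydroxyl does not react and no stereocentre is touched.

Step 11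
Reactants: 20 methyl (5S,7R,8R,10R)-8β-acetoxy-5α-hydroxy-3-oxoeudesma-4(15),11(13)-dien-12-oate
Product: 21 methyl (3S,5S,7R,8R,10R)-8β-acetoxy-3β,5α-dihydroxyeudesma-4(15),11(13)-dien-12-oate
Conditions: Me4NBH(OAc)3, MeCN/AcOH 1:1, −30 °C
Reagents that add atoms: none
Why: Evans–Saksena hydroxyl-directed reduction: the borohydride exchanges an acetate for the axial 5α-hydroxyl and delivers hydride intramolecularly to the α-face of the C3 ketone, so the new hydroxyl is 3β (equatorial and anti to the 5-hydroxyl), and the reagent reduces neither the esters nor the alkenes.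

Step 12
Reactants: 21 methyl (3S,5S,7R,8R,10R)-8β-acetoxy-3β,5α-dihydroxyeudesma-4(15),11(13)-dien-12-oate; 22 angelic acid
Product: 24 methyl (3S,5S,7R,8R,10R)-8β-acetoxy-3β-angeloyloxy-5α-hydroxyeudesma-4(15),11(13)-dien-12-oate, via mixed anhydride 23 (not isolated)
Conditions: 22, 2,4,6-trichlorobenzoyl chloride, Et3N, PhMe, rt; then 21, PhMe, 80 °C (no DMAP)
Reagents that add atoms: none
Why: Yamaguchi esterification through the mixed 2,4,6-trichlorobenzoic anhydride without a nucleophilic catalyst, a protocol under which the (Z)-geometry of angelates is retained; the equatorial allylic 3β-hydroxyl is acylated with retention at C3 and the tertiary 5-hydroxyl does not react.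

**Compound list**

1 | (R)-(−)-carvone, (5R)-2-methyl-5-(prop-1-en-2-yl)cyclohex-2-en-1-one | CC1=CC[C@@H](C(C)=C)CC1=O | starting material
2 | trimethyl{[(3R)-6-methyl-3-(prop-1-en-2-yl)cyclohexa-1,5-dien-1-yl]oxy}silane | CC1=CC[C@@H](C(C)=C)C=C1O[Si](C)(C)C | intermediate
3 | (5R,6S)-2-methyl-6-[(phenylsulfanyl)methyl]-5-(prop-1-en-2-yl)cyclohex-2-en-1-one (CH2SPh trans to isopropenyl) | CC1=CC[C@@H](C(C)=C)[C@H](CSc2ccccc2)C1=O | intermediate
4 | methyl acetate | COC(C)=O | starting material
5 | methyl 2-[(1R,5R,6S)-1-hydroxy-2-methyl-6-[(phenylsulfanyl)methyl]-5-(prop-1-en-2-yl)cyclohex-2-en-1-yl]acetate (hydroxyl cis to isopropenyl) | COC(=O)C[C@@]1(O)[C@@H](CSc2ccccc2)[C@H](C(C)=C)CC=C1C | intermediate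
6 | methyl 2-[(1R,5R,6S)-1-(2-bromo-1-ethoxyethoxy)-2-methyl-6-[(phenylsulfanyl)methyl]-5-(prop-1-en-2-yl)cyclohex-2-en-1-yl]acetate (both acetal epimers) | COC(=O)C[C@@]1(OC(CBr)OCC)[C@@H](CSc2ccccc2)[C@H](C(C)=C)CC=C1C | intermediate
7 | methyl 2-[(3aR,6R,7S,7aR)-2-ethoxy-3a-methyl-7-[(phenylsulfanyl)methyl]-6-(prop-1-en-2-yl)octahydro-1-benzofuran-7a-yl]acetate (cis-fused; both C2 epimers) | COC(=O)C[C@]12OC(OCC)C[C@@]1(C)CC[C@@H](C(C)=C)[C@@H]2CSc1ccccc1 | intermediate
8 | 2-[(3aR,6R,7S,7aR)-2-ethoxy-3a-methyl-7-[(phenylsulfanyl)methyl]-6-(prop-1-en-2-yl)octahydro-1-benzofuran-7a-yl]acetaldehyde | O=CC[C@]12OC(OCC)C[C@@]1(C)CC[C@@H](C(C)=C)[C@@H]2CSc1ccccc1 | intermediate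
9 | methyl propiolate (methyl prop-2-ynoate) | C#CC(=O)OC | starting material
10 | [1-(methoxycarbonyl)ethenyl]bis(2-methylpropyl)aluminium | C=C(C(=O)OC)[Al](CC(C)C)CC(C)C | intermediate
11 | methyl 4-[(3aR,6R,7S,7aR)-2-ethoxy-3a-methyl-7-[(phenylsulfanyl)methyl]-6-(prop-1-en-2-yl)octahydro-1-benzofuran-7a-yl]-3-hydroxy-2-methylidenebutanoate (both carbinol epimers) | C=C(C(=O)OC)C(O)C[C@]12OC(OCC)C[C@@]1(C)CC[C@@H](C(C)=C)[C@@H]2CSc1ccccc1 | intermediate
12 | methyl (2Z)-2-(bromomethyl)-4-[(3aR,6R,7S,7aR)-2-ethoxy-3a-methyl-7-[(phenylsulfanyl)methyl]-6-(prop-1-en-2-yl)octahydro-1-benzofuran-7a-yl]but-2-enoate | COC(=O)/C(CBr)=C/C[C@]12OC(OCC)C[C@@]1(C)CC[C@@H](C(C)=C)[C@@H]2CSc1ccccc1 | intermediate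
13 | compound 12 with the isopropenyl group replaced by 1-hydroperoxy-1-methoxyethyl and the sulfide oxidised to the sulfoxide | COC(=O)/C(CBr)=C/C[C@]12OC(OCC)C[C@@]1(C)CC[C@@H](C(C)(OC)OO)[C@@H]2CS(=O)c1ccccc1 | intermediate
14 | the corresponding 6-[(2,2,6,6-tetramethylpiperidin-1-yl)oxy] ether at C3 of the target numbering (both epimers; sulfoxide) | COC(=O)/C(CBr)=C/C[C@]12OC(OCC)C[C@@]1(C)CCC(ON3C(C)(C)CCCC3(C)C)[C@@H]2CS(=O)c1ccccc1 | intermediate
15 | methyl (2Z)-2-(bromomethyl)-4-[2-ethoxy-3a-methyl-6-oxo-7-[(phenylsulfinyl)methyl]octahydro-1-benzofuran-7a-yl]but-2-enoate (ring-fusion centres as in 12) | COC(=O)/C(CBr)=C/C[C@]12OC(OCC)C[C@@]1(C)CCC(=O)[C@@H]2CS(=O)c1ccccc1 | intermediate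
16 | methyl (2Z)-2-(bromomethyl)-4-[(3aR,7aS)-2-ethoxy-3a-methyl-7-methylidene-6-oxooctahydro-1-benzofuran-7a-yl]but-2-enoate | COC(=O)/C(CBr)=C/C[C@]12OC(OCC)C[C@@]1(C)CCC(=O)C2=C | intermediate
17 | methyl (2Z)-2-(bromomethyl)-4-[(3aR,7aS)-2-hydroxy-3a-methyl-7-methylidene-6-oxooctahydro-1-benzofuran-7a-yl]but-2-enoate (lactol) | COC(=O)/C(CBr)=C/C[C@]12OC(O)C[C@@]1(C)CCC(=O)C2=C | intermediate
18 | methyl (2Z)-4-[(1S,2R)-1-hydroxy-2-methyl-6-methylidene-5-oxo-2-(2-oxoethyl)cyclohexyl]-2-(indiomethyl)but-2-enoate (allylic reagent of monovalent indium; open hydroxy aldehyde form) | O=CC[C@@]1(C)CCC(=O)C(=C)[C@]1(O)C/C=C(\C[In])C(=O)OC | intermediate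
19 | methyl (5S,7R,8R,10R)-5α,8β-dihydroxy-3-oxoeudesma-4(15),11(13)-dien-12-oate | C=C(C(=O)OC)[C@H]1C[C@@]2(O)C(=C)C(=O)CC[C@]2(C)C[C@H]1O | intermediate
20 | methyl (5S,7R,8R,10R)-8β-acetoxy-5α-hydroxy-3-oxoeudesma-4(15),11(13)-dien-12-oate | C=C(C(=O)OC)[C@H]1C[C@@]2(O)C(=C)C(=O)CC[C@]2(C)C[C@H]1OC(C)=O | intermediate
21 | methyl (3S,5S,7R,8R,10R)-8β-acetoxy-3β,5α-dihydroxyeudesma-4(15),11(13)-dien-12-oate | C=C(C(=O)OC)[C@H]1C[C@@]2(O)C(=C)[C@@H](O)CC[C@]2(C)C[C@H]1OC(C)=O | intermediate
22 | angelic acid, (2Z)-2-methylbut-2-enoic acid | C/C=C(/C)C(=O)O | starting material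
23 | (2Z)-2-methylbut-2-enoic 2,4,6-trichlorobenzoic anhydride | C/C=C(/C)C(=O)OC(=O)c1c(Cl)cc(Cl)cc1Cl | intermediate
24 | methyl (3S,5S,7R,8R,10R)-8β-acetoxy-3β-angeloyloxy-5α-hydroxyeudesma-4(15),11(13)-dien-12-oate | C=C(C(=O)OC)[C@H]1C[C@@]2(O)C(=C)[C@@H](OC(=O)/C(C)=C\C)CC[C@]2(C)C[C@H]1OC(C)=O | target

Total step count: 12. Longest linear sequence: 12 steps, from (R)-carvone 1 to 24.

**Steps most likely to fail**

1. Step 9 (key step). The ring closure may show poor facial selectivity, because the C8 oxygen must go axial, syn to the angular methyl. The trans isomer may form if the allyl metal equilibrates, and the cis hydroxy ester may lactonise. The fallback would set C8 by hydride delivery and starts from 19 as whatever C7/C8 mixture forms. Dess–Martin periodinane (NaHCO3, CH2Cl2) would give methyl (5S,7R,10R)-5α-hydroxy-3,8-dioxoeudesma-4(15),11(13)-dien-12-oate F1, in which C7 can settle to the equatorial side chain. Me4NBH(OAc)3 would reduce only the β-hydroxy ketone at C3 to methyl (3S,5S,7R,10R)-3β,5α-dihydroxy-8-oxoeudesma-4(15),11(13)-dien-12-oate F2. Yamaguchi angeloylation as in step 12 would give methyl (3S,5S,7R,10R)-3β-angeloyloxy-5α-hydroxy-8-oxoeudesma-4(15),11(13)-dien-12-oate F3. LiAlH(OtBu)3 (THF, −78 to −30 °C) would then attack the C8 ketone from the α-face, anti to the 10β-methyl, and Ac2O/DMAP added to the same flask would acetylate the 8β-alkoxide. The fallback comes back to the route at 24.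

2. Step 8. Ozone may attack the trisubstituted enoate before the isopropenyl group is consumed, the C3 radical may escape trapping, or the sulfoxide elimination may stay incomplete. The fallback would move the cleavage to the ester stage and use a Criegee rearrangement; it starts from 7. O3 in CH2Cl2/MeOH at −78 °C, then Ac2O, Et3N and DMAP, would give methyl 2-[6-acetoxy-2-ethoxy-3a-methyl-7-[(phenylsulfinyl)methyl]octahydro-1-benzofuran-7a-yl]acetate F4, with the acetoxy group in place of the isopropenyl group and with retention. iBu2AlH at −78 °C would give 2-[2-ethoxy-6-hydroxy-3a-methyl-7-[(phenylsulfinyl)methyl]octahydro-1-benzofuran-7a-yl]acetaldehyde F5. Vinylalumination as in step 6 would give methyl 4-[2-ethoxy-6-hydroxy-3a-methyl-7-[(phenylsulfinyl)methyl]octahydro-1-benzofuran-7a-yl]-3-hydroxy-2-methylidenebutanoate F6. The Corey–Kim reagent, which converts only the allylic alcohol, would give methyl (2Z)-2-(bromomethyl)-4-[2-ethoxy-6-hydroxy-3a-methyl-7-[(phenylsulfinyl)methyl]octahydro-1-benzofuran-7a-yl]but-2-enoate F7. Dess–Martin oxidation of the remaining carbinol would give keto sulfoxide 15, which on warming to 40 °C would lose benzenesulfenic acid. The fallback comes back to the route at 16.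

3. Step 2. The basic lithium enolate may enolise the ketone, which would expel thiophenolate (E1cB), or the addition may show poor facial selectivity. The fallback would use a Reformatsky reaction, in which a non-basic zinc enolate is generated in the presence of the ketone (methyl bromoacetate, activated Zn, THF, 40 °C). It starts from 3 and comes back to the route at 5; it makes no new compound, hence the entry F0.

**Further compounds**

F1 | step 9 | methyl (5S,7R,10R)-5α-hydroxy-3,8-dioxoeudesma-4(15),11(13)-dien-12-oate | C=C(C(=O)OC)[C@H]1C[C@@]2(O)C(=C)C(=O)CC[C@]2(C)CC1=O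
F2 | step 9 | methyl (3S,5S,7R,10R)-3β,5α-dihydroxy-8-oxoeudesma-4(15),11(13)-dien-12-oate | C=C(C(=O)OC)[C@H]1C[C@@]2(O)C(=C)[C@@H](O)CC[C@]2(C)CC1=O
F3 | step 9 | methyl (3S,5S,7R,10R)-3β-angeloyloxy-5α-hydroxy-8-oxoeudesma-4(15),11(13)-dien-12-oate | C=C(C(=O)OC)[C@H]1C[C@@]2(O)C(=C)[C@@H](OC(=O)/C(C)=C\C)CC[C@]2(C)CC1=O
F4 | step 8 | methyl 2-[6-acetoxy-2-ethoxy-3a-methyl-7-[(phenylsulfinyl)methyl]octahydro-1-benzofuran-7a-yl]acetate (ring centres as in 7) | COC(=O)C[C@]12OC(OCC)C[C@@]1(C)CC[C@@H](OC(C)=O)[C@@H]2CS(=O)c1ccccc1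
F5 | step 8 | 2-[2-ethoxy-6-hydroxy-3a-methyl-7-[(phenylsulfinyl)methyl]octahydro-1-benzofuran-7a-yl]acetaldehyde | O=CC[C@]12OC(OCC)C[C@@]1(C)CC[C@@H](O)[C@@H]2CS(=O)c1ccccc1
F6 | step 8 | methyl 4-[2-ethoxy-6-hydroxy-3a-methyl-7-[(phenylsulfinyl)methyl]octahydro-1-benzofuran-7a-yl]-3-hydroxy-2-methylidenebutanoate | C=C(C(=O)OC)C(O)C[C@]12OC(OCC)C[C@@]1(C)CC[C@@H](O)[C@@H]2CS(=O)c1ccccc1
F7 | step 8 | methyl (2Z)-2-(bromomethyl)-4-[2-ethoxy-6-hydroxy-3a-methyl-7-[(phenylsulfinyl)methyl]octahydro-1-benzofuran-7a-yl]but-2-enoate | COC(=O)/C(CBr)=C/C[C@]12OC(OCC)C[C@@]1(C)CC[C@@H](O)[C@@H]2CS(=O)c1ccccc1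
F0 | step 2 | none | none
A1 | direct plan | methyl (2Z,6E,10E)-12-acetoxy-6,10-dimethyl-4-oxo-2-[(trimethylsilyl)methyl]dodeca-2,6,10-trienoate | COC(=O)/C(C[Si](C)(C)C)=C/C(=O)C/C(C)=C/CC/C(C)=C/COC(C)=O
A2 | direct plan | methyl (7R)-8-oxogermacra-1(10)E,4E,11(13)-trien-12-oate | C=C(C(=O)OC)[C@H]1C/C=C(\C)CC/C=C(\C)CC1=O
A3 | direct plan | methyl (5S,7R,10R)-8-oxoeudesma-4(15),11(13)-dien-12-oate | C=C(C(=O)OC)[C@H]1C[C@H]2C(=C)CCC[C@]2(C)CC1=O
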